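**Retrosynthetic overview**

- The strategy rests on one feature of ring C: C2 is a methylene held between O1 and the only stereocentre, C3. The C2–C3 bond is therefore made last, by inserting a C3 carbene into a C–H bond of an ortho methoxy group of ring A, which closes ring C and sets C3 under catalyst control.
- The carbene precursor is an α-diazo deoxybenzoin. The diazo group comes from diazo transfer to the ketone; the ketone comes from addition of a 2,6-dimethoxy-4-silyloxyphenyl metal (silylated 3,5-dimethoxyphenol, lithiated between the methoxy groups) to a chromenylacetaldehyde, then oxidation.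
- The chromenylacetaldehyde comes from one-carbon homologation of 5-hydroxy-2,2-dimethyl-2H-chromene-6-carbaldehyde, whose pyran ring is annulated onto 2,4-dihydroxybenzaldehyde with 3-methylbut-2-enal.
- Ring order: rings A and B are bought, the dimethylpyran ring is formed first (step 1), ring C last (step 9). Chelation-controlled cleavage of the 5-methyl ether and buffered fluoride desilylation finish the synthesis.

Key step: step 9

Assumption: Rh2(S-PTTL)4 is taken to deliver the (3R) configuration by analogy with related insertions of aryl-substituted carbenoids; should the (3S) isomer predominate, the enantiomeric catalyst Rh2(R-PTTL)4 is used and nothing else changes.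

**Route**

Step 1
Reactants: 1 2,4-dihydroxybenzaldehyde; 2 3-methylbut-2-enal
Product: 4 5-hydroxy-2,2-dimethyl-2H-chromene-6-carbaldehyde, via ortho-quinone methide 3 (not isolated)
Conditions: Ca(OH)2, MeOH, rt
Reagents that add atoms: none
Why: Base-mediated chromenylation of a resorcinol with an enal (Knoevenagel-type condensation, then oxa-6π electrocyclisation): the phenolate carbon between the two oxygens condenses with the aldehyde of 2, loss of water gives 3, and the ring closes through the non-chelated 4-oxygen, leaving the 2-OH hydrogen-bonded to the formyl group.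

Step 2
Reactants: 4 5-hydroxy-2,2-dimethyl-2H-chromene-6-carbaldehyde
Product: 5 5-[(tert-butyldiphenylsilyl)oxy]-2,2-dimethyl-2H-chromene-6-carbaldehyde
Conditions: TBDPSCl, imidazole, DMAP (cat.), DMF, 50 °C
Reagents that add atoms: tert-butyl(chloro)diphenylsilane, CC(C)(C)[Si](Cl)(c1ccccc1)c1ccccc1
Why: Standard phenol silylation; the tert-butyldiphenylsilyl group is chosen because it should survive ylide, aqueous acid, organometallic and amidine base, and because in step 9 its nearest C–H bonds could only close a seven-membered ring onto C3.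

Step 3
Reactants: 5 5-[(tert-butyldiphenylsilyl)oxy]-2,2-dimethyl-2H-chromene-6-carbaldehyde
Product: 6 tert-butyl{[6-(2-methoxyethenyl)-2,2-dimethyl-2H-chromen-5-yl]oxy}diphenylsilane (E/Z mixture)
Conditions: Ph3P(CH2OMe)Cl, KN(SiMe3)2, THF, 0 °C; then 5, 0 °C to rt
Reagents that add atoms: (methoxymethyl)triphenylphosphonium chloride, [Cl-].COC[P+](c1ccccc1)(c1ccccc1)c1ccccc1
Why: Wittig olefination with the non-stabilised methoxymethylene ylide adds the one carbon needed; the E/Z ratio is irrelevant because both isomers give the same aldehyde.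

Step 4
Reactants: 6 tert-butyl{[6-(2-methoxyethenyl)-2,2-dimethyl-2H-chromen-5-yl]oxy}diphenylsilane
Product: 7 {5-[(tert-butyldiphenylsilyl)oxy]-2,2-dimethyl-2H-chromen-6-yl}acetaldehyde
Conditions: 2 M aq HCl, THF, 40 °C
Reagents that add atoms: water, O
Why: Acid-catalysed enol ether hydrolysis; the enol ether is protonated much faster than the styrenic chromene double bond and the aryl silyl ether is acid-stable, so mild aqueous acid should unmask the arylacetaldehyde, which is used at once.

Step 5
Reactants: 8 3,5-dimethoxyphenol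
Product: 9 (3,5-dimethoxyphenoxy)tri(propan-2-yl)silane
Conditions: TIPSCl, imidazole, DMF, rt
Reagents that add atoms: chlorotri(propan-2-yl)silane, CC(C)[Si](Cl)(C(C)C)C(C)C
Why: Standard phenol silylation; the triisopropylsilyl group does not direct lithiation to its own ortho positions, resists anionic silyl migration, and should tolerate the amidine base of step 8.

Step 6
Reactants: 9 (3,5-dimethoxyphenoxy)tri(propan-2-yl)silane; 7 {5-[(tert-butyldiphenylsilyl)oxy]-2,2-dimethyl-2H-chromen-6-yl}acetaldehyde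
Product: 12 rac-1-{2,6-dimethoxy-4-[(triisopropylsilyl)oxy]phenyl}-2-{5-[(tert-butyldiphenylsilyl)oxy]-2,2-dimethyl-2H-chromen-6-yl}ethan-1-ol, via aryllithium 10 (not isolated), via arylcerium dichloride 11 (not isolated)
Conditions: 9, n-BuLi, THF, 0 °C to rt; CeCl3 (anhydrous), THF, −78 °C; then 7, −78 °C; sat. aq NH4Cl, −78 °C
Reagents that add atoms: none
Why: Directed ortho-metalation at the position flanked by both methoxy groups, transmetalation to the weakly basic organocerium reagent, and 1,2-addition to the enolisable aldehyde (organocerium carbonyl addition); the carbinol centre forms racemic and is erased in step 7, and the cold quench guards against silyl migration to the new alkoxide.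

Step 7
Reactants: 12 rac-1-{2,6-dimethoxy-4-[(triisopropylsilyl)oxy]phenyl}-2-{5-[(tert-butyldiphenylsilyl)oxy]-2,2-dimethyl-2H-chromen-6-yl}ethan-1-ol
Product: 13 1-{2,6-dimethoxy-4-[(triisopropylsilyl)oxy]phenyl}-2-{5-[(tert-butyldiphenylsilyl)oxy]-2,2-dimethyl-2H-chromen-6-yl}ethan-1-one
Conditions: Dess–Martin periodinane, NaHCO3, CH2Cl2, 0 °C to rt
Reagents that add atoms: none
Why: Dess–Martin oxidation under bicarbonate buffering should convert the acid-sensitive, electron-rich benzylic alcohol into the deoxybenzoin without touching the chromene or the silyl ethers.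

Step 8
Reactants: 13 1-{2,6-dimethoxy-4-[(triisopropylsilyl)oxy]phenyl}-2-{5-[(tert-butyldiphenylsilyl)oxy]-2,2-dimethyl-2H-chromen-6-yl}ethan-1-one
Product: 14 2-diazo-1-{2,6-dimethoxy-4-[(triisopropylsilyl)oxy]phenyl}-2-{5-[(tert-butyldiphenylsilyl)oxy]-2,2-dimethyl-2H-chromen-6-yl}ethan-1-one
Conditions: p-ABSA, DBU, MeCN, 0 °C to rt
Reagents that add atoms: 4-acetamidobenzenesulfonyl azide, CC(=O)Nc1ccc(cc1)S(=O)(=O)N=[N+]=[N-]
Why: Regitz diazo transfer; the methylene of a deoxybenzoin, activated by both the ketone and the aryl ring, is acidic enough for DBU, and its enolate takes the diazo group from the sulfonyl azide.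

Step 9
Reactants: 14 2-diazo-1-{2,6-dimethoxy-4-[(triisopropylsilyl)oxy]phenyl}-2-{5-[(tert-butyldiphenylsilyl)oxy]-2,2-dimethyl-2H-chromen-6-yl}ethan-1-one
Product: 15 (3R)-3-{5-[(tert-butyldiphenylsilyl)oxy]-2,2-dimethyl-2H-chromen-6-yl}-5-methoxy-7-[(triisopropylsilyl)oxy]-2,3-dihydro-4H-chromen-4-one
Conditions: Rh2(S-PTTL)4 (2 mol %), 4 Å MS, PhCF3, 0 °C, slow addition of 14 at high dilution
Reagents that add atoms: none
Why: Rh2(S-PTTL)4, the dirhodium tetrakis[N-phthaloyl-(S)-tert-leucinate] complex of divalent rhodium, expels N2 from 14 to give an electrophilic aryl keto carbenoid whose carbon (the future C3) accepts the C–H σ bond of an ortho methoxy group of ring A in a concerted, asynchronous, hydride-transfer-like three-centre transition state, forming C2–C3 and C3–H together and releasing the catalyst. The closest known reaction type is the dirhodium-carboxylate-catalysed intramolecular C–H insertion of 2-alkoxyaryl α-diazo ketones next to the ether oxygen to give chroman-4-ones, run here with an aryl-substituted (donor–acceptor) carbenoid of the kind that phthalimido amino acid dirhodium catalysts cyclise enantioselectively. Ring C closes as a six-membered ring by 1,6-insertion through the array C3–C4–C4a–C8a–O1–CH3, the only size available because the atom in the 1,5-position is oxygen. The C3 stereocentre is set by the catalyst, whose crown of phthalimido tert-leucinate ligands leaves one face of the rhodium-bound carbene open to the approaching methyl group, and the medium is neutral and free of base, so the acidic C3–H that forms is not enolised. The step needs enantioface selectivity at C3 and chemoselectivity for C–H insertion over oxonium ylide formation with methyl [1,2]-shift, Wolff rearrangement and intermolecular cyclopropanation of the chromene olefin; the sterically demanding, electron-withdrawing carboxylates, the low temperature and slow addition at high dilution serve this. Site selectivity comes from the substrate: the two ortho methoxy groups of ring A are equivalent by symmetry and leave no aromatic C–H next to the ketone, and the nearest C–H bonds of the 2'-O-silyl group could only close a seven-membered ring.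

Step 10
Reactants: 15 (3R)-3-{5-[(tert-butyldiphenylsilyl)oxy]-2,2-dimethyl-2H-chromen-6-yl}-5-methoxy-7-[(triisopropylsilyl)oxy]-2,3-dihydro-4H-chromen-4-one
Product: 16 (3R)-3-{5-[(tert-butyldiphenylsilyl)oxy]-2,2-dimethyl-2H-chromen-6-yl}-5-hydroxy-7-[(triisopropylsilyl)oxy]-2,3-dihydro-4H-chromen-4-one
Conditions: MgI2·OEt2, THF, 45 °C; cold 0.5 M aq HCl work-up
Reagents that add atoms: none
Why: Chelation-assisted ether cleavage: magnesium held between the C4 carbonyl oxygen and the peri 5-methoxy oxygen activates only that methyl group for SN2 attack by iodide, and the absence of an amine base together with the acidic quench should keep the enolisable C3 centre intact.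

Step 11
Reactants: 16 (3R)-3-{5-[(tert-butyldiphenylsilyl)oxy]-2,2-dimethyl-2H-chromen-6-yl}-5-hydroxy-7-[(triisopropylsilyl)oxy]-2,3-dihydro-4H-chromen-4-one
Product: 17 (3R)-5,7-dihydroxy-3-(5-hydroxy-2,2-dimethyl-2H-chromen-6-yl)-2,3-dihydro-4H-chromen-4-one
Conditions: Bu4NF, AcOH (1:1.5), THF, 0 °C to rt
Reagents that add atoms: none
Why: Fluoride-mediated desilylation of both aryl silyl ethers (phenoxides are good leaving groups from silicon); the acetic acid buffer should hold the medium below the basicity at which the C3–H of an isoflavanone enolises, so the (3R) centre is carried unchanged into the target.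

**Compound list**

1 | 2,4-dihydroxybenzaldehyde | O=Cc1ccc(O)cc1O | starting material
2 | 3-methylbut-2-enal | CC(C)=CC=O | starting material
3 | 2-hydroxy-3-(3-methylbut-2-en-1-ylidene)-4-oxocyclohexa-1,5-diene-1-carbaldehyde (ortho-quinone methide, not isolated) | O=CC1=C(O)C(=CC=C(C)C)C(=O)C=C1 | intermediate
4 | 5-hydroxy-2,2-dimethyl-2H-chromene-6-carbaldehyde | CC1(C)C=Cc2c(O)c(C=O)ccc2O1 | intermediate
5 | 5-[(tert-butyldiphenylsilyl)oxy]-2,2-dimethyl-2H-chromene-6-carbaldehyde | CC1(C)C=Cc2c(O[Si](c3ccccc3)(c3ccccc3)C(C)(C)C)c(C=O)ccc2O1 | intermediate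
6 | tert-butyl{[6-(2-methoxyethenyl)-2,2-dimethyl-2H-chromen-5-yl]oxy}diphenylsilane (E/Z mixture) | CC1(C)C=Cc2c(O[Si](c3ccccc3)(c3ccccc3)C(C)(C)C)c(C=COC)ccc2O1 | intermediate
7 | {5-[(tert-butyldiphenylsilyl)oxy]-2,2-dimethyl-2H-chromen-6-yl}acetaldehyde | CC1(C)C=Cc2c(O[Si](c3ccccc3)(c3ccccc3)C(C)(C)C)c(CC=O)ccc2O1 | intermediate
8 | 3,5-dimethoxyphenol | COc1cc(O)cc(OC)c1 | starting material
9 | (3,5-dimethoxyphenoxy)tri(propan-2-yl)silane | COc1cc(OC)cc(O[Si](C(C)C)(C(C)C)C(C)C)c1 | intermediate
10 | {2,6-dimethoxy-4-[(triisopropylsilyl)oxy]phenyl}lithium (not isolated) | [Li]c1c(OC)cc(O[Si](C(C)C)(C(C)C)C(C)C)cc1OC | intermediate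
11 | dichloro{2,6-dimethoxy-4-[(triisopropylsilyl)oxy]phenyl}cerium (not isolated) | Cl[Ce](Cl)c1c(OC)cc(O[Si](C(C)C)(C(C)C)C(C)C)cc1OC | intermediate
12 | rac-1-{2,6-dimethoxy-4-[(triisopropylsilyl)oxy]phenyl}-2-{5-[(tert-butyldiphenylsilyl)oxy]-2,2-dimethyl-2H-chromen-6-yl}ethan-1-ol | COc1cc(O[Si](C(C)C)(C(C)C)C(C)C)cc(OC)c1C(O)Cc1ccc2OC(C)(C)C=Cc2c1O[Si](c1ccccc1)(c1ccccc1)C(C)(C)C | intermediate
13 | 1-{2,6-dimethoxy-4-[(triisopropylsilyl)oxy]phenyl}-2-{5-[(tert-butyldiphenylsilyl)oxy]-2,2-dimethyl-2H-chromen-6-yl}ethan-1-one | COc1cc(O[Si](C(C)C)(C(C)C)C(C)C)cc(OC)c1C(=O)Cc1ccc2OC(C)(C)C=Cc2c1O[Si](c1ccccc1)(c1ccccc1)C(C)(C)C | intermediate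
14 | 2-diazo-1-{2,6-dimethoxy-4-[(triisopropylsilyl)oxy]phenyl}-2-{5-[(tert-butyldiphenylsilyl)oxy]-2,2-dimethyl-2H-chromen-6-yl}ethan-1-one | COc1cc(O[Si](C(C)C)(C(C)C)C(C)C)cc(OC)c1C(=O)C(=[N+]=[N-])c1ccc2OC(C)(C)C=Cc2c1O[Si](c1ccccc1)(c1ccccc1)C(C)(C)C | intermediate
15 | (3R)-3-{5-[(tert-butyldiphenylsilyl)oxy]-2,2-dimethyl-2H-chromen-6-yl}-5-methoxy-7-[(triisopropylsilyl)oxy]-2,3-dihydro-4H-chromen-4-one | CC1(C)C=Cc2c(ccc([C@@H]3COc4cc(O[Si](C(C)C)(C(C)C)C(C)C)cc(OC)c4C3=O)c2O[Si](c5ccccc5)(c5ccccc5)C(C)(C)C)O1 | intermediate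
16 | (3R)-3-{5-[(tert-butyldiphenylsilyl)oxy]-2,2-dimethyl-2H-chromen-6-yl}-5-hydroxy-7-[(triisopropylsilyl)oxy]-2,3-dihydro-4H-chromen-4-one | CC1(C)C=Cc2c(ccc([C@@H]3COc4cc(O[Si](C(C)C)(C(C)C)C(C)C)cc(O)c4C3=O)c2O[Si](c5ccccc5)(c5ccccc5)C(C)(C)C)O1 | intermediate
17 | (3R)-5,7-dihydroxy-3-(5-hydroxy-2,2-dimethyl-2H-chromen-6-yl)-2,3-dihydro-4H-chromen-4-one | CC1(C)C=Cc2c(ccc([C@@H]3COc4cc(O)cc(O)c4C3=O)c2O)O1 | target

**Step count**

Total: 11 steps. Longest linear sequence: 10 steps (steps 1–4 and 6–11, from 2,4-dihydroxybenzaldehyde); step 5 is the one-step side branch to the ring A partner.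

**Steps most likely to fail, with fallbacks**

Step 9. The carbenoid may attack the methoxy oxygen instead of its C–H bond, giving a cyclic oxonium ylide that ends in a methyl [1,2]-shift. Ring A may also migrate to the carbene carbon (Wolff rearrangement), or the catalyst may discriminate poorly between the two faces at C3. The fallback avoids carbenoid chemistry altogether; it sets out from 13 and comes back at 15. MgI2·OEt2 in THF should cleave one of the two equivalent ortho methyl ethers of 13 through the magnesium chelate to give 1-{2-hydroxy-6-methoxy-4-[(triisopropylsilyl)oxy]phenyl}-2-{5-[(tert-butyldiphenylsilyl)oxy]-2,2-dimethyl-2H-chromen-6-yl}ethan-1-one F1. Heating with N,N-dimethylformamide dimethyl acetal in toluene (enaminone formation, then cyclisation with loss of dimethylamine) should close ring C as the isoflavone 3-{5-[(tert-butyldiphenylsilyl)oxy]-2,2-dimethyl-2H-chromen-6-yl}-5-methoxy-7-[(triisopropylsilyl)oxy]-4H-chromen-4-one F2. Asymmetric transfer hydrogenation with RuCl(p-cymene)(TsDPEN) (ligand enantiomer chosen to give the 3R,4R product) and HCO2H/Et3N should reduce C2=C3 and then, with dynamic kinetic resolution of the base-labile C3 centre, the ketone, giving the cis alcohol (3R,4R)-3-{5-[(tert-butyldiphenylsilyl)oxy]-2,2-dimethyl-2H-chromen-6-yl}-5-methoxy-7-[(triisopropylsilyl)oxy]chroman-4-ol F3. Buffered Dess–Martin oxidation of F3 under neutral conditions returns 15.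

Step 10. The C3–H may be enolised through the magnesium chelate of the ketone, or by the magnesium phenoxide that the reaction itself produces, eroding the enantiomeric purity. The fallback moves the ether cleavage to the achiral stage; it sets out from 13 and comes back at 17. The mono-demethylation described above gives the hydroxy ketone F1. TIPSOTf and 2,6-lutidine should then give 1-{2-methoxy-4,6-bis[(triisopropylsilyl)oxy]phenyl}-2-{5-[(tert-butyldiphenylsilyl)oxy]-2,2-dimethyl-2H-chromen-6-yl}ethan-1-one F4. Diazo transfer as in step 8 should give 2-diazo-1-{2-methoxy-4,6-bis[(triisopropylsilyl)oxy]phenyl}-2-{5-[(tert-butyldiphenylsilyl)oxy]-2,2-dimethyl-2H-chromen-6-yl}ethan-1-one F5. Insertion with Rh2(S-PTTL)4 into the single remaining methoxy group should give (3R)-3-{5-[(tert-butyldiphenylsilyl)oxy]-2,2-dimethyl-2H-chromen-6-yl}-5,7-bis[(triisopropylsilyl)oxy]-2,3-dihydro-4H-chromen-4-one F6. Buffered fluoride under the conditions of step 11 then gives 17 directly, so no Lewis acid meets the stereocentre.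

Step 6. The organometallic may deprotonate the arylacetaldehyde instead of adding to it, or the aryl silyl group may migrate to the newly formed alkoxide. The fallback replaces carbonyl addition and oxidation by an acylation; it sets out from 7 and comes back at 13. Pinnick oxidation (NaClO2, NaH2PO4, 2-methylbut-2-ene, t-BuOH/H2O) should give {5-[(tert-butyldiphenylsilyl)oxy]-2,2-dimethyl-2H-chromen-6-yl}acetic acid F7. Coupling with N,O-dimethylhydroxylamine hydrochloride (EDC·HCl, i-Pr2NEt, CH2Cl2) should give 2-{5-[(tert-butyldiphenylsilyl)oxy]-2,2-dimethyl-2H-chromen-6-yl}-N-methoxy-N-methylacetamide F8. Addition of aryllithium 10 at −78 °C forms a stable chelated tetrahedral adduct that carries no free alkoxide and collapses on work-up to ketone 13 without an oxidation step.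

**Further compounds**

F1 | step 9 | 1-{2-hydroxy-6-methoxy-4-[(triisopropylsilyl)oxy]phenyl}-2-{5-[(tert-butyldiphenylsilyl)oxy]-2,2-dimethyl-2H-chromen-6-yl}ethan-1-one | COc1cc(O[Si](C(C)C)(C(C)C)C(C)C)cc(O)c1C(=O)Cc1ccc2OC(C)(C)C=Cc2c1O[Si](c1ccccc1)(c1ccccc1)C(C)(C)C
F2 | step 9 | 3-{5-[(tert-butyldiphenylsilyl)oxy]-2,2-dimethyl-2H-chromen-6-yl}-5-methoxy-7-[(triisopropylsilyl)oxy]-4H-chromen-4-one | CC1(C)C=Cc2c(ccc(C3=COc4cc(O[Si](C(C)C)(C(C)C)C(C)C)cc(OC)c4C3=O)c2O[Si](c5ccccc5)(c5ccccc5)C(C)(C)C)O1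
F3 | step 9 | (3R,4R)-3-{5-[(tert-butyldiphenylsilyl)oxy]-2,2-dimethyl-2H-chromen-6-yl}-5-methoxy-7-[(triisopropylsilyl)oxy]chroman-4-ol | CC1(C)C=Cc2c(ccc([C@@H]3COc4cc(O[Si](C(C)C)(C(C)C)C(C)C)cc(OC)c4[C@@H]3O)c2O[Si](c5ccccc5)(c5ccccc5)C(C)(C)C)O1
F4 | step 10 | 1-{2-methoxy-4,6-bis[(triisopropylsilyl)oxy]phenyl}-2-{5-[(tert-butyldiphenylsilyl)oxy]-2,2-dimethyl-2H-chromen-6-yl}ethan-1-one | COc1cc(O[Si](C(C)C)(C(C)C)C(C)C)cc(O[Si](C(C)C)(C(C)C)C(C)C)c1C(=O)Cc1ccc2OC(C)(C)C=Cc2c1O[Si](c1ccccc1)(c1ccccc1)C(C)(C)C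
F5 | step 10 | 2-diazo-1-{2-methoxy-4,6-bis[(triisopropylsilyl)oxy]phenyl}-2-{5-[(tert-butyldiphenylsilyl)oxy]-2,2-dimethyl-2H-chromen-6-yl}ethan-1-one | COc1cc(O[Si](C(C)C)(C(C)C)C(C)C)cc(O[Si](C(C)C)(C(C)C)C(C)C)c1C(=O)C(=[N+]=[N-])c1ccc2OC(C)(C)C=Cc2c1O[Si](c1ccccc1)(c1ccccc1)C(C)(C)C
F6 | step 10 | (3R)-3-{5-[(tert-butyldiphenylsilyl)oxy]-2,2-dimethyl-2H-chromen-6-yl}-5,7-bis[(triisopropylsilyl)oxy]-2,3-dihydro-4H-chromen-4-one | CC1(C)C=Cc2c(ccc([C@@H]3COc4cc(O[Si](C(C)C)(C(C)C)C(C)C)cc(O[Si](C(C)C)(C(C)C)C(C)C)c4C3=O)c2O[Si](c5ccccc5)(c5ccccc5)C(C)(C)C)O1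
F7 | step 6 | {5-[(tert-butyldiphenylsilyl)oxy]-2,2-dimethyl-2H-chromen-6-yl}acetic acid | OC(=O)Cc1ccc2OC(C)(C)C=Cc2c1O[Si](c1ccccc1)(c1ccccc1)C(C)(C)C
F8 | step 6 | 2-{5-[(tert-butyldiphenylsilyl)oxy]-2,2-dimethyl-2H-chromen-6-yl}-N-methoxy-N-methylacetamide | CON(C)C(=O)Cc1ccc2OC(C)(C)C=Cc2c1O[Si](c1ccccc1)(c1ccccc1)C(C)(C)C
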